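**Retrosynthetic overview**

- C9=C10 is cut by Julia–Kocienski olefination into a C1–C9 dioxane aldehyde and a C10–C14 phenyltetrazolyl sulfone; the sulfone comes from a Johnson–Claisen rearrangement of (R,E)-1-phenylbut-2-en-1-ol, which sets C12.
- The only ring, the 1,2-dioxane O1–O2–C3–C4–C5–C6, is closed once and late. O–C6 forms by 6-exo peroxymercuration of a C6=C7 alkene by a C3 hydroperoxide, itself installed by SN2 inversion of a (3R) mesylate; C1–C2 come from malonate homologation of a C3 acid and C3 from a Noyori reduction.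
- The strategy rests on C4 and C8: two CH(CH3) units of mirror-related sense placed symmetrically about C6 (C4–C5–C6–C7–C8). With C6=C7 as a temporary alkene, an Ireland–Claisen shift of the C7 propionate forms C4–C5 and relays C7, set together with C8 in one Evans aldol, to C4.
- Order: C7/C8 (aldol), then C4 and E-C6=C7 (Ireland–Claisen), then C1–C3, then the dioxane ring, then C9=C10, and the C1 acid last, so that no β-peroxy carbonyl group meets base.

Key step: step 5

Remark: atoms are numbered along the chain from the acid carbon C1 to the phenyl-bearing C14 in every intermediate; ring positions 3–6 of the 1,2-dioxane coincide with C3–C6, and the target is read from its SMILES as (3S,4S,6R,8R,12S), 9E,13E.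

**Route**

Step 1
Reactants: 1 (R)-4-benzyl-3-propionyloxazolidin-2-one; 2 methacrolein
Product: 4 (4R)-4-benzyl-3-[(2R,3R)-3-hydroxy-2,4-dimethylpent-4-enoyl]oxazolidin-2-one, via Z-boron enolate 3 (not isolated)
Conditions: Bu2BOTf, iPr2NEt, CH2Cl2, −78 → 0 °C; then pH 7 buffer, MeOH, 30% H2O2, 0 °C
Reagents that add atoms: none
Why: Evans syn aldol, in which the Z-boron enolate reacts through a Zimmerman–Traxler chair on the enolate face away from the benzyl group, so the auxiliary sets C8 and C7 together while methacrolein supplies C5, C6 and the C6 methyl.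

Step 2
Reactants: 4 (4R)-4-benzyl-3-[(2R,3R)-3-hydroxy-2,4-dimethylpent-4-enoyl]oxazolidin-2-one
Product: 5 (2S,3R)-2,4-dimethylpent-4-ene-1,3-diol
Conditions: LiBH4, MeOH (1 equiv), THF, 0 °C
Reagents that add atoms: none
Why: Reductive cleavage of the imide by LiBH4 gives the C9 primary alcohol and returns the auxiliary without touching the stereocentres or the alkene.

Step 3
Reactants: 5 (2S,3R)-2,4-dimethylpent-4-ene-1,3-diol
Product: 6 (2S,3R)-1-[(tert-butyldiphenylsilyl)oxy]-2,4-dimethylpent-4-en-3-ol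
Conditions: TBDPSCl, imidazole, CH2Cl2, 0 °C
Reagents that add atoms: tert-butyl(chloro)diphenylsilane, CC(C)(C)[Si](Cl)(c1ccccc1)c1ccccc1
Why: Silyl ether formation is much faster at the primary C9 hydroxyl than at the hindered secondary allylic C7 hydroxyl.

Step 4
Reactants: 6 (2S,3R)-1-[(tert-butyldiphenylsilyl)oxy]-2,4-dimethylpent-4-en-3-ol; 7 propionyl chloride
Product: 8 (2S,3R)-1-[(tert-butyldiphenylsilyl)oxy]-2,4-dimethylpent-4-en-3-yl propanoate
Conditions: pyridine, DMAP (cat.), CH2Cl2, 0 °C → rt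
Reagents that add atoms: none
Why: DMAP-catalysed esterification of the secondary allylic alcohol attaches the C3–C4 propionate unit with retention at C7.

Step 5
Reactants: 8 (2S,3R)-1-[(tert-butyldiphenylsilyl)oxy]-2,4-dimethylpent-4-en-3-yl propanoate
Product: 11 (2S,4E,6R)-7-[(tert-butyldiphenylsilyl)oxy]-2,4,6-trimethylhept-4-enoic acid, via E-silyl ketene acetal 9 (not isolated), via trimethylsilyl ester 10 (not isolated)
Conditions: LiN(iPr)2 (LDA), THF, −78 °C; Me3SiCl/Et3N, −78 °C → rt, then 50 °C; 1 M HCl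
Reagents that add atoms: none
Why: Ireland–Claisen rearrangement: kinetic deprotonation with LDA in THF without polar cosolvent should give the enolate whose methyl is cis to the allylic oxygen, which is trapped as the (E)-O-silyl ketene acetal and on warming undergoes a concerted suprafacial [3,3] shift that forms C4–C5 and breaks C7–O, the silyl ester being hydrolysed on acidic work-up. The closest known reaction type is the Ireland–Claisen rearrangement of propionates of secondary 2-methylallylic alcohols to E-trisubstituted γ,δ-unsaturated acids. No ring is closed; the only cyclic array is the six-membered chair transition state. The new C4 stereocentre is controlled by the C7 carbinol: in the chair the C8-bearing substituent on C7 is equatorial (axial would clash 1,3-diaxially with the silyloxy group on C3), which fixes the E geometry of C6=C7 and lets C5 bond to one face of the ketene acetal only, so (7R) is relayed to (4S) while C7 becomes sp2. The step needs one enolate geometry and chair over boat; the first is secured by cosolvent-free kinetic enolisation and the second by the equatorial preference just named, the contact between the C6 methyl and the pseudo-axial C4 methyl being the interaction that could erode it.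

Step 6
Reactants: 11 (2S,4E,6R)-7-[(tert-butyldiphenylsilyl)oxy]-2,4,6-trimethylhept-4-enoic acid; 12 potassium methyl malonate
Product: 14 methyl (4S,6E,8R)-9-[(tert-butyldiphenylsilyl)oxy]-4,6,8-trimethyl-3-oxonon-6-enoate, via acyl imidazolide 13 (not isolated)
Conditions: CDI, THF, rt; then 12, MgCl2, Et3N, MeCN, rt → 45 °C; 1 M HCl
Reagents that add atoms: none
Why: Masamune–Brooks homologation, in which the acyl imidazolide C-acylates the magnesium enolate of the malonate half-ester and decarboxylation leaves the β-keto ester with C1 and C2 added, under near-neutral conditions that should not epimerise C4.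

Step 7
Reactants: 14 methyl (4S,6E,8R)-9-[(tert-butyldiphenylsilyl)oxy]-4,6,8-trimethyl-3-oxonon-6-enoate
Product: 15 methyl (3R,4S,6E,8R)-9-[(tert-butyldiphenylsilyl)oxy]-3-hydroxy-4,6,8-trimethylnon-6-enoate
Conditions: H2 (4 atm), [RuCl2((S)-BINAP)]2·NEt3 (1 mol %), MeOH, 50 °C
Reagents that add atoms: none
Why: Noyori asymmetric hydrogenation of a β-keto ester, in which the chelated keto ester accepts hydride from the (S)-BINAP–ruthenium catalyst on one carbonyl face under catalyst control to set (3R), the isolated trisubstituted alkene and the silyl ether being inert at this pressure.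

Step 8
Reactants: 15 methyl (3R,4S,6E,8R)-9-[(tert-butyldiphenylsilyl)oxy]-3-hydroxy-4,6,8-trimethylnon-6-enoate
Product: 16 (3R,4S,6E,8R)-9-[(tert-butyldiphenylsilyl)oxy]-4,6,8-trimethylnon-6-ene-1,3-diol
Conditions: LiAlH4, THF, 0 °C
Reagents that add atoms: none
Why: LiAlH4 reduction of the ester to the primary alcohol removes the acidifying carbonyl, so that C3 can later carry a leaving group without β-elimination.

Step 9
Reactants: 16 (3R,4S,6E,8R)-9-[(tert-butyldiphenylsilyl)oxy]-4,6,8-trimethylnon-6-ene-1,3-diol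
Product: 17 (3R,4S,6E,8R)-9-[(tert-butyldiphenylsilyl)oxy]-4,6,8-trimethyl-1-(trityloxy)non-6-en-3-ol
Conditions: TrCl, Et3N, DMAP (cat.), CH2Cl2, rt
Reagents that add atoms: trityl chloride, ClC(c1ccccc1)(c1ccccc1)c1ccccc1
Why: Trityl ether formation is selective for the primary C1 hydroxyl on steric grounds, and the trityl group should survive alkaline peroxide, mercury acetate and fluoride yet leave under mild acid after the silyl group is gone.

Step 10
Reactants: 17 (3R,4S,6E,8R)-9-[(tert-butyldiphenylsilyl)oxy]-4,6,8-trimethyl-1-(trityloxy)non-6-en-3-ol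
Product: 18 (3R,4S,6E,8R)-9-[(tert-butyldiphenylsilyl)oxy]-4,6,8-trimethyl-1-(trityloxy)non-6-en-3-yl methanesulfonate
Conditions: MsCl, Et3N, CH2Cl2, −10 °C
Reagents that add atoms: methanesulfonyl chloride, CS(=O)(=O)Cl
Why: Mesylate formation at the C3 alcohol proceeds with retention and provides the leaving group for the peroxide displacement.

Step 11
Reactants: 18 (3R,4S,6E,8R)-9-[(tert-butyldiphenylsilyl)oxy]-4,6,8-trimethyl-1-(trityloxy)non-6-en-3-yl methanesulfonate
Product: 19 (3S,4S,6E,8R)-9-[(tert-butyldiphenylsilyl)oxy]-4,6,8-trimethyl-1-(trityloxy)non-6-en-3-yl hydroperoxide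
Conditions: 50% aq. H2O2 (excess), KOH, MeOH–THF, 0 °C → rt
Reagents that add atoms: hydrogen peroxide, OO
Why: SN2 displacement of a secondary sulfonate by hydroperoxide anion (alkaline hydrogen peroxide displacement) inverts C3 from R to S, the α-effect nucleophile and the absence of a carbonyl at C1 favouring substitution over elimination, and unactivated alkenes, silyl ethers and trityl ethers tolerate alkaline peroxide.

Step 12
Reactants: 19 (3S,4S,6E,8R)-9-[(tert-butyldiphenylsilyl)oxy]-4,6,8-trimethyl-1-(trityloxy)non-6-en-3-yl hydroperoxide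
Product: 21 (3S,4S,6R)-6-[(2R)-3-[(tert-butyldiphenylsilyl)oxy]-2-methylpropyl]-4,6-dimethyl-3-[2-(trityloxy)ethyl]-1,2-dioxane, via organomercury acetate 20 (not isolated)
Conditions: Hg(OAc)2, CH2Cl2, 0 °C → rt; then NaBH4, 3 M NaOH, 0 °C
Reagents that add atoms: none
Why: Intramolecular peroxymercuration followed by hydride demercuration, in which divalent mercury activates C6=C7 and the C3 hydroperoxide attacks the more substituted C6 in a 6-exo Markovnikov closure through a chair with the C4 methyl and the mercurated C7 branch equatorial and the C6 methyl axial, which should set (6R), after which NaBH4 replaces mercury at C7 by hydrogen without reducing the O–O bond.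

Step 13
Reactants: 21 (3S,4S,6R)-6-[(2R)-3-[(tert-butyldiphenylsilyl)oxy]-2-methylpropyl]-4,6-dimethyl-3-[2-(trityloxy)ethyl]-1,2-dioxane
Product: 22 (2R)-3-[(3S,4S,6R)-4,6-dimethyl-3-[2-(trityloxy)ethyl]-1,2-dioxan-6-yl]-2-methylpropan-1-ol
Conditions: Bu4NF, AcOH, THF, rt
Reagents that add atoms: none
Why: Fluoride desilylation of the primary silyl ether, buffered with acetic acid so that neither the trityl ether nor the dialkyl peroxide meets strong base.

Step 14
Reactants: 22 (2R)-3-[(3S,4S,6R)-4,6-dimethyl-3-[2-(trityloxy)ethyl]-1,2-dioxan-6-yl]-2-methylpropan-1-ol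
Product: 23 (2R)-3-[(3S,4S,6S)-4,6-dimethyl-3-[2-(trityloxy)ethyl]-1,2-dioxan-6-yl]-2-methylpropanal
Conditions: Dess–Martin periodinane, NaHCO3, CH2Cl2, 0 °C → rt
Reagents that add atoms: none
Why: Dess–Martin oxidation gives the C9 aldehyde under buffered, non-reducing conditions that leave the O–O bond and the α-stereocentre C8 intact, the aldehyde being used at once.

Step 15
Reactants: 24 (E)-but-2-enal; 25 phenylmagnesium bromide
Product: 26 rac-(E)-1-phenylbut-2-en-1-ol
Conditions: THF, −78 → 0 °C; aq. NH4Cl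
Reagents that add atoms: none
Why: Grignard 1,2-addition to the enal gives the racemic secondary allylic alcohol that carries C12–C14 and the phenyl ring.

Step 16
Reactants: 26 rac-(E)-1-phenylbut-2-en-1-ol
Product: 27 (R,E)-1-phenylbut-2-en-1-ol
Conditions: Ti(OiPr)4, D-(−)-diisopropyl tartrate, tBuOOH (0.6 equiv), 4 Å MS, CH2Cl2, −20 °C
Reagents that add atoms: none
Why: Sharpless kinetic resolution, in which the D-(−)-tartrate catalyst should epoxidise the (S)-alcohol much faster to its erythro epoxy alcohol, so that the (R)-alcohol is recovered enantioenriched at slightly over half conversion.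

Step 17
Reactants: 27 (R,E)-1-phenylbut-2-en-1-ol; 28 triethyl orthoacetate
Product: 30 ethyl (3S,4E)-3-methyl-5-phenylpent-4-enoate, via mixed ketene acetal 29 (not isolated)
Conditions: EtCO2H (cat.), neat 28, 135 °C, EtOH distilled off
Reagents that add atoms: none
Why: Johnson–Claisen rearrangement, in which the mixed ketene acetal reacts through a chair with phenyl equatorial, giving the E styrene and transferring the carbinol configuration suprafacially to C12 (S) while adding C10 and C11.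

Step 18
Reactants: 30 ethyl (3S,4E)-3-methyl-5-phenylpent-4-enoate
Product: 31 (3S,4E)-3-methyl-5-phenylpent-4-en-1-ol
Conditions: LiAlH4, Et2O, 0 °C
Reagents that add atoms: none
Why: LiAlH4 reduction of the ester gives the C10 primary alcohol and leaves the styrene and C12 untouched.

Step 19
Reactants: 31 (3S,4E)-3-methyl-5-phenylpent-4-en-1-ol
Product: 32 5-{[(3S,4E)-3-methyl-5-phenylpent-4-en-1-yl]sulfanyl}-1-phenyl-1H-tetrazole
Conditions: 1-phenyl-1H-tetrazole-5-thiol, PPh3, DIAD, THF, 0 °C → rt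
Reagents that add atoms: 1-phenyl-1H-tetrazole-5-thiol, Sc1nnnn1-c1ccccc1
Why: Mitsunobu thioetherification of the primary alcohol with the acidic tetrazole thiol involves no stereocentre.

Step 20
Reactants: 32 5-{[(3S,4E)-3-methyl-5-phenylpent-4-en-1-yl]sulfanyl}-1-phenyl-1H-tetrazole
Product: 33 5-{[(3S,4E)-3-methyl-5-phenylpent-4-en-1-yl]sulfonyl}-1-phenyl-1H-tetrazole
Conditions: 30% H2O2, (NH4)6Mo7O24·4H2O (cat.), EtOH, 0 °C → rt
Reagents that add atoms: hydrogen peroxide, OO
Why: Molybdate-catalysed sulfide-to-sulfone oxidation with H2O2, under which a 1,2-disubstituted styrene is not expected to be epoxidised.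

Step 21
Reactants: 23 (2R)-3-[(3S,4S,6S)-4,6-dimethyl-3-[2-(trityloxy)ethyl]-1,2-dioxan-6-yl]-2-methylpropanal; 33 5-{[(3S,4E)-3-methyl-5-phenylpent-4-en-1-yl]sulfonyl}-1-phenyl-1H-tetrazole
Product: 34 (3S,4S,6R)-6-[(2R,3E,6S,7E)-2,6-dimethyl-8-phenylocta-3,7-dien-1-yl]-4,6-dimethyl-3-[2-(trityloxy)ethyl]-1,2-dioxane
Conditions: 33, KN(SiMe3)2, DME, −60 °C; then 23, −60 °C → rt
Reagents that add atoms: none
Why: Julia–Kocienski olefination, in which the potassium sulfonyl carbanion adds to the aldehyde and Smiles rearrangement with loss of SO2 and tetrazololate gives C9=C10, E-selective for the potassium/DME combination with an α-branched aldehyde, the addition at −60 °C being faster than enolisation at C8 or attack on the hindered dialkyl peroxide.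

Step 22
Reactants: 34 (3S,4S,6R)-6-[(2R,3E,6S,7E)-2,6-dimethyl-8-phenylocta-3,7-dien-1-yl]-4,6-dimethyl-3-[2-(trityloxy)ethyl]-1,2-dioxane
Product: 35 2-[(3S,4S,6R)-6-[(2R,3E,6S,7E)-2,6-dimethyl-8-phenylocta-3,7-dien-1-yl]-4,6-dimethyl-1,2-dioxan-3-yl]ethan-1-ol
Conditions: p-TsOH·H2O (cat.), MeOH–CH2Cl2, 0 °C → rt
Reagents that add atoms: none
Why: Acid-catalysed methanolysis of the trityl ether frees the C1 alcohol, and 1,2-dioxanes and isolated alkenes tolerate dilute sulfonic acid.

Step 23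
Reactants: 35 2-[(3S,4S,6R)-6-[(2R,3E,6S,7E)-2,6-dimethyl-8-phenylocta-3,7-dien-1-yl]-4,6-dimethyl-1,2-dioxan-3-yl]ethan-1-ol
Product: 37 2-[(3S,4S,6R)-6-[(2R,3E,6S,7E)-2,6-dimethyl-8-phenylocta-3,7-dien-1-yl]-4,6-dimethyl-1,2-dioxan-3-yl]acetic acid, via aldehyde 36 (not isolated)
Conditions: TEMPO (cat.), PhI(OAc)2, MeCN–pH 7 phosphate buffer, rt
Reagents that add atoms: water, O
Why: Oxoammonium (TEMPO) oxidation with PhI(OAc)2 as terminal oxidant takes the primary alcohol through the aldehyde and its hydrate to the acid under near-neutral, non-reducing conditions compatible with the peroxide and both alkenes.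

**Compound list**

1 | (R)-4-benzyl-3-propionyloxazolidin-2-one | CCC(=O)N1[C@H](Cc2ccccc2)COC1=O | starting material
2 | methacrolein | C=C(C)C=O | starting material
3 | dibutylboron Z-enolate of 1 | C/C=C(\OB(CCCC)CCCC)N1[C@H](Cc2ccccc2)COC1=O | intermediate
4 | (4R)-4-benzyl-3-[(2R,3R)-3-hydroxy-2,4-dimethylpent-4-enoyl]oxazolidin-2-one | O=C1OC[C@@H](Cc2ccccc2)N1C(=O)[C@H](C)[C@@H](O)C(C)=C | intermediate
5 | (2S,3R)-2,4-dimethylpent-4-ene-1,3-diol | OC[C@H](C)[C@@H](O)C(C)=C | intermediate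
6 | (2S,3R)-1-[(tert-butyldiphenylsilyl)oxy]-2,4-dimethylpent-4-en-3-ol | CC(C)(C)[Si](c1ccccc1)(c1ccccc1)OC[C@H](C)[C@@H](O)C(C)=C | intermediate
7 | propionyl chloride | CCC(=O)Cl | starting material
8 | (2S,3R)-1-[(tert-butyldiphenylsilyl)oxy]-2,4-dimethylpent-4-en-3-yl propanoate (7R,8S in chain numbering) | CC(C)(C)[Si](c1ccccc1)(c1ccccc1)OC[C@H](C)[C@@H](OC(=O)CC)C(C)=C | intermediate
9 | (E)-O-trimethylsilyl ketene acetal of 8 (methyl cis to the allylic oxygen) | CC(C)(C)[Si](c1ccccc1)(c1ccccc1)OC[C@H](C)[C@@H](O/C(=C\C)O[Si](C)(C)C)C(C)=C | intermediate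
10 | trimethylsilyl (2S,4E,6R)-7-[(tert-butyldiphenylsilyl)oxy]-2,4,6-trimethylhept-4-enoate | CC(C)(C)[Si](c1ccccc1)(c1ccccc1)OC[C@H](C)/C=C(\C)C[C@H](C)C(=O)O[Si](C)(C)C | intermediate
11 | (2S,4E,6R)-7-[(tert-butyldiphenylsilyl)oxy]-2,4,6-trimethylhept-4-enoic acid (4S,8R in chain numbering) | CC(C)(C)[Si](c1ccccc1)(c1ccccc1)OC[C@H](C)/C=C(\C)C[C@H](C)C(=O)O | intermediate
12 | potassium methyl malonate | COC(=O)CC(=O)[O-].[K+] | starting material
13 | 1-[(2S,4E,6R)-7-[(tert-butyldiphenylsilyl)oxy]-2,4,6-trimethylhept-4-enoyl]imidazole | CC(C)(C)[Si](c1ccccc1)(c1ccccc1)OC[C@H](C)/C=C(\C)C[C@H](C)C(=O)n1ccnc1 | intermediate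
14 | methyl (4S,6E,8R)-9-[(tert-butyldiphenylsilyl)oxy]-4,6,8-trimethyl-3-oxonon-6-enoate | CC(C)(C)[Si](c1ccccc1)(c1ccccc1)OC[C@H](C)/C=C(\C)C[C@H](C)C(=O)CC(=O)OC | intermediate
15 | methyl (3R,4S,6E,8R)-9-[(tert-butyldiphenylsilyl)oxy]-3-hydroxy-4,6,8-trimethylnon-6-enoate | CC(C)(C)[Si](c1ccccc1)(c1ccccc1)OC[C@H](C)/C=C(\C)C[C@H](C)[C@H](O)CC(=O)OC | intermediate
16 | (3R,4S,6E,8R)-9-[(tert-butyldiphenylsilyl)oxy]-4,6,8-trimethylnon-6-ene-1,3-diol | CC(C)(C)[Si](c1ccccc1)(c1ccccc1)OC[C@H](C)/C=C(\C)C[C@H](C)[C@H](O)CCO | intermediate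
17 | (3R,4S,6E,8R)-9-[(tert-butyldiphenylsilyl)oxy]-4,6,8-trimethyl-1-(trityloxy)non-6-en-3-ol | CC(C)(C)[Si](c1ccccc1)(c1ccccc1)OC[C@H](C)/C=C(\C)C[C@H](C)[C@H](O)CCOC(c1ccccc1)(c1ccccc1)c1ccccc1 | intermediate
18 | (3R,4S,6E,8R)-9-[(tert-butyldiphenylsilyl)oxy]-4,6,8-trimethyl-1-(trityloxy)non-6-en-3-yl methanesulfonate | CC(C)(C)[Si](c1ccccc1)(c1ccccc1)OC[C@H](C)/C=C(\C)C[C@H](C)[C@H](OS(C)(=O)=O)CCOC(c1ccccc1)(c1ccccc1)c1ccccc1 | intermediate
19 | (3S,4S,6E,8R)-9-[(tert-butyldiphenylsilyl)oxy]-4,6,8-trimethyl-1-(trityloxy)non-6-en-3-yl hydroperoxide | CC(C)(C)[Si](c1ccccc1)(c1ccccc1)OC[C@H](C)/C=C(\C)C[C@H](C)[C@@H](OO)CCOC(c1ccccc1)(c1ccccc1)c1ccccc1 | intermediate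
20 | C7-acetoxymercurio derivative of 21 (anti adduct; 3S,4S,6S,7R,8S in chain numbering, the letters at C6 and C8 differing from 21 only through the priority of mercury) | CC(C)(C)[Si](c1ccccc1)(c1ccccc1)OC[C@H](C)[C@@H]([Hg]OC(C)=O)[C@]1(C)C[C@H](C)[C@H](CCOC(c2ccccc2)(c2ccccc2)c2ccccc2)OO1 | intermediate
21 | (3S,4S,6R)-6-[(2R)-3-[(tert-butyldiphenylsilyl)oxy]-2-methylpropyl]-4,6-dimethyl-3-[2-(trityloxy)ethyl]-1,2-dioxane | CC(C)(C)[Si](c1ccccc1)(c1ccccc1)OC[C@H](C)C[C@]1(C)C[C@H](C)[C@H](CCOC(c2ccccc2)(c2ccccc2)c2ccccc2)OO1 | intermediate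
22 | (2R)-3-[(3S,4S,6R)-4,6-dimethyl-3-[2-(trityloxy)ethyl]-1,2-dioxan-6-yl]-2-methylpropan-1-ol | OC[C@H](C)C[C@]1(C)C[C@H](C)[C@H](CCOC(c2ccccc2)(c2ccccc2)c2ccccc2)OO1 | intermediate
23 | (2R)-3-[(3S,4S,6S)-4,6-dimethyl-3-[2-(trityloxy)ethyl]-1,2-dioxan-6-yl]-2-methylpropanal | O=C[C@H](C)C[C@]1(C)C[C@H](C)[C@H](CCOC(c2ccccc2)(c2ccccc2)c2ccccc2)OO1 | intermediate
24 | (E)-but-2-enal | C/C=C/C=O | starting material
25 | phenylmagnesium bromide | Br[Mg]c1ccccc1 | starting material
26 | rac-(E)-1-phenylbut-2-en-1-ol | C/C=C/C(O)c1ccccc1 | intermediate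
27 | (R,E)-1-phenylbut-2-en-1-ol | C/C=C/[C@@H](O)c1ccccc1 | intermediate
28 | triethyl orthoacetate | CCOC(C)(OCC)OCC | starting material
29 | 1-ethoxyvinyl ether of 27 (mixed ketene acetal) | C=C(OCC)O[C@H](/C=C/C)c1ccccc1 | intermediate
30 | ethyl (3S,4E)-3-methyl-5-phenylpent-4-enoate | CCOC(=O)C[C@H](C)/C=C/c1ccccc1 | intermediate
31 | (3S,4E)-3-methyl-5-phenylpent-4-en-1-ol | OCC[C@H](C)/C=C/c1ccccc1 | intermediate
32 | 5-{[(3S,4E)-3-methyl-5-phenylpent-4-en-1-yl]sulfanyl}-1-phenyl-1H-tetrazole | c1ccccc1-n1nnnc1SCC[C@H](C)/C=C/c1ccccc1 | intermediate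
33 | 5-{[(3S,4E)-3-methyl-5-phenylpent-4-en-1-yl]sulfonyl}-1-phenyl-1H-tetrazole | c1ccccc1-n1nnnc1S(=O)(=O)CC[C@H](C)/C=C/c1ccccc1 | intermediate
34 | (3S,4S,6R)-6-[(2R,3E,6S,7E)-2,6-dimethyl-8-phenylocta-3,7-dien-1-yl]-4,6-dimethyl-3-[2-(trityloxy)ethyl]-1,2-dioxane | C[C@H](/C=C/c1ccccc1)C/C=C/[C@H](C)C[C@]1(C)C[C@H](C)[C@H](CCOC(c2ccccc2)(c2ccccc2)c2ccccc2)OO1 | intermediate
35 | 2-[(3S,4S,6R)-6-[(2R,3E,6S,7E)-2,6-dimethyl-8-phenylocta-3,7-dien-1-yl]-4,6-dimethyl-1,2-dioxan-3-yl]ethan-1-ol | C[C@H](/C=C/c1ccccc1)C/C=C/[C@H](C)C[C@]1(C)C[C@H](C)[C@H](CCO)OO1 | intermediate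
36 | 2-[(3S,4S,6R)-6-[(2R,3E,6S,7E)-2,6-dimethyl-8-phenylocta-3,7-dien-1-yl]-4,6-dimethyl-1,2-dioxan-3-yl]acetaldehyde | C[C@H](/C=C/c1ccccc1)C/C=C/[C@H](C)C[C@]1(C)C[C@H](C)[C@H](CC=O)OO1 | intermediate
37 | 2-[(3S,4S,6R)-6-[(2R,3E,6S,7E)-2,6-dimethyl-8-phenylocta-3,7-dien-1-yl]-4,6-dimethyl-1,2-dioxan-3-yl]acetic acid | C[C@H](/C=C/c1ccccc1)C/C=C/[C@H](C)C[C@]1(C)C[C@H](C)[C@H](CC(=O)O)OO1 | target

**Step count**

Total steps: 23. Longest linear sequence: 17 (steps 1–14 and 21–23); steps 15–20 form the side-chain branch.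

**Steps most likely to fail**

Step 11. Elimination of the β-branched secondary mesylate may outrun substitution, the reaction may stall in the partly aqueous medium, or the silyl ether may be lost to alkaline peroxide. The fallback replaces aqueous peroxide by alkylation of a protected hydroperoxide under anhydrous conditions and sets out from alcohol 17. Triflation (Tf2O, 2,6-lutidine, CH2Cl2, −78 °C) gives the (3R)-triflate F1. Alkylation of 2-methoxyprop-2-yl hydroperoxide (KOtBu, THF, 0 °C) with F1 gives, with inversion, the (3S)-2-methoxyprop-2-yl peroxyketal F2. Brief hydrolysis (AcOH–THF–H2O, rt), much faster for the peroxyketal than for the trityl ether, releases hydroperoxide 19, where the route is rejoined.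

Step 12. Attack on the wrong face of C6=C7 would give the C6 epimer, and during demercuration the β-peroxy C7 radical may fragment to an epoxide with opening of the ring. The fallback avoids mercury and any C7 radical by inverting the polarity of ring closure, and sets out from mesylate 18. Isayama–Mukaiyama peroxidation (Co(thd)2 cat., thd = 2,2,6,6-tetramethylheptane-3,5-dionate, O2, Et3SiH, ClCH2CH2Cl, rt) places the peroxide on the tertiary C6 and hydrogen on C7, giving the triethylsilyl peroxide mesylate F3 as a C6 epimer mixture. Bu4NF (1 equiv, THF, 0 °C) frees the tertiary hydroperoxide mesylate F4. KOtBu with 18-crown-6 (THF, 0 °C) closes O–C3 by 6-exo-tet SN2 with the same inversion at C3, giving 21 together with its C6 epimer F5, from which it is separated by chromatography; the route is rejoined at 21.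

Step 5. Incomplete control of enolate geometry or leakage through a boat transition state would erode the C4 configuration, and the C4 epimers are hard to separate at the acid stage. The fallback sets C4 by auxiliary-controlled alkylation instead of relay from C7 and sets out from alcohol 6. Bromination with allylic transposition (PBr3, pyridine cat., Et2O, −10 °C) gives the primary E allylic bromide F6. Evans alkylation of the sodium enolate of 1 (NaN(SiMe3)2, THF, −78 °C) with F6, on the face away from the benzyl group, gives the (4S)-imide F7. Cleavage with LiOH/H2O2 (THF–H2O, 0 °C) gives acid 11, where the route is rejoined.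

**Further compounds**

F1 | step 11 | (3R,4S,6E,8R)-9-[(tert-butyldiphenylsilyl)oxy]-4,6,8-trimethyl-1-(trityloxy)non-6-en-3-yl trifluoromethanesulfonate | CC(C)(C)[Si](c1ccccc1)(c1ccccc1)OC[C@H](C)/C=C(\C)C[C@H](C)[C@H](OS(=O)(=O)C(F)(F)F)CCOC(c1ccccc1)(c1ccccc1)c1ccccc1
F2 | step 11 | 2-methoxyprop-2-yl (3S,4S,6E,8R)-9-[(tert-butyldiphenylsilyl)oxy]-4,6,8-trimethyl-1-(trityloxy)non-6-en-3-yl peroxide | CC(C)(C)[Si](c1ccccc1)(c1ccccc1)OC[C@H](C)/C=C(\C)C[C@H](C)[C@@H](OOC(C)(C)OC)CCOC(c1ccccc1)(c1ccccc1)c1ccccc1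
F3 | step 12 | (3R,4S,8R)-9-[(tert-butyldiphenylsilyl)oxy]-4,6,8-trimethyl-6-[(triethylsilyl)peroxy]-1-(trityloxy)nonan-3-yl methanesulfonate (C6 epimer mixture) | CC(C)(C)[Si](c1ccccc1)(c1ccccc1)OC[C@H](C)CC(C)(OO[Si](CC)(CC)CC)C[C@H](C)[C@H](OS(C)(=O)=O)CCOC(c1ccccc1)(c1ccccc1)c1ccccc1
F4 | step 12 | (3R,4S,8R)-9-[(tert-butyldiphenylsilyl)oxy]-6-hydroperoxy-4,6,8-trimethyl-1-(trityloxy)nonan-3-yl methanesulfonate (C6 epimer mixture) | CC(C)(C)[Si](c1ccccc1)(c1ccccc1)OC[C@H](C)CC(C)(OO)C[C@H](C)[C@H](OS(C)(=O)=O)CCOC(c1ccccc1)(c1ccccc1)c1ccccc1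
F5 | step 12 | (3S,4S,6S)-6-[(2R)-3-[(tert-butyldiphenylsilyl)oxy]-2-methylpropyl]-4,6-dimethyl-3-[2-(trityloxy)ethyl]-1,2-dioxane (C6 epimer of 21) | CC(C)(C)[Si](c1ccccc1)(c1ccccc1)OC[C@H](C)C[C@@]1(C)C[C@H](C)[C@H](CCOC(c2ccccc2)(c2ccccc2)c2ccccc2)OO1
F6 | step 5 | {[(2R,3E)-5-bromo-2,4-dimethylpent-3-en-1-yl]oxy}(tert-butyl)diphenylsilane | CC(C)(C)[Si](c1ccccc1)(c1ccccc1)OC[C@H](C)/C=C(\C)CBr
F7 | step 5 | (4R)-4-benzyl-3-[(2S,4E,6R)-7-[(tert-butyldiphenylsilyl)oxy]-2,4,6-trimethylhept-4-enoyl]oxazolidin-2-one | CC(C)(C)[Si](c1ccccc1)(c1ccccc1)OC[C@H](C)/C=C(\C)C[C@H](C)C(=O)N1[C@H](Cc2ccccc2)COC1=O
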